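The earlier runs and the new flask are simulated with constants of no real substance, noise included.

The free catalyst is single-handed and the two substrates are mirror images, so the symmetric case is our zero: equal use of both substrates means an excess of zero.

common to all: left-handed substrate 0.070 M; right-handed substrate 0.070 M
- teal: reagent 0.21 M; free catalyst 62 µM; added ligand 0.11 mM; run made earlier
- amber: reagent 0.21 M; free catalyst 62 µM; added ligand 0.24 mM; run made earlier
- red: reagent 0.21 M; free catalyst 93 µM; added ligand 0.16 mM; run made earlier
- flask: reagent 0.210 M; free catalyst 62 µM; added ligand 0.16 mM; time 5.0 h

- teal (time / h: left-handed product / %, right-handed product / %): 1.00: 9.2, 0.7; 2.00: 11.2, 1.4; 3.00: 12.4, 0; 4.00: 13.1, 1.4; 5.00: 14.4, 0.9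
- amber (time / h: left-handed product / %, right-handed product / %): 0.417: 5.4, 0; 0.833: 5.3, 0.2; 1.33: 9.6, 0.2; 2.50: 10.3, 0; 5.00: 13.5, 0
- red (time / h: left-handed product / %, right-handed product / %): 0.417: 8.4, 0.1; 0.833: 8.0, 0; 1.33: 9.6, 0; 2.50: 12.0, 0.1; 5.00: 12.7, 0.5

(readings scatter by 1 percentage point)

- free catalyst is single-handed; left-handed substrate and right-handed substrate are mirror images of each other, charged as a racemate, each of them at the stated concentration
- an excess is below zero if the other one leads

- excess of left-handed product over right-handed product in the product at 30 min
- excess of left-handed product over right-handed product in the product at 5.0 h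
- part of the left-handed substrate and right-handed substrate charged together that has reacted at 5.0 h

But teal ends with 14.4% of left-handed product against 0.9% of right-handed, and a reading scatters by 1 percentage point, so these two readings tell us that teal's excess is high but not how high.

The amount can be carried further. We call D the exposure of a substrate: the natural logarithm of its charge over what is left of it. The left-handed substrate is half of what the percentages count, and teal and amber have the flask's free catalyst, with added ligand below and above the flask's, so the sum of their final left-handed readings is our mean fraction of left-handed substrate used. That gives a read D = 0.327, and, with the right-handed substrate not counted, we reckon 14.0% reacted in the flask.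

The forecast says 95% at 30 min, 94% at 5.0 h and 14% reacted, holding that “The 5 h totals are about 13–15% regardless of ligand”.

    reagent + free catalyst + left-handed substrate → free catalyst + left-handed product (k = 13.3 M⁻² s⁻¹)
    reagent + free catalyst + right-handed substrate → free catalyst + right-handed product (k = 0.102 M⁻² s⁻¹)
    2 free catalyst → spent catalyst (k = 15.3 M⁻¹ s⁻¹)
    free catalyst + added ligand ⇌ idle complex (K = 10100 M⁻¹, k = 0.329 M⁻¹ s⁻¹)

The flask gives 98.4% at 30 min, 98.2% at 5.0 h and 12.7% reacted, all within the margins. At 5.00 h the flask keeps 75% of its left-handed substrate against 99.8% of its right-handed, so its left-handed D is 0.291 and its right-handed D 0.00223. The neighbour flask, charged with 0.53 M of reagent, ends with the same 2.79% of free catalyst as the flask. Scaling D with the reagent charge, as for a pseudo-first-order loss, gives 0.734, or 48.0% of left-handed substrate left, and that neighbour keeps 48%.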